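**Retrosynthetic overview**

Numbering: C1 ketone, C2 (carries C7H2–O), C3, C4 (O-tigloyl), C5 (isopropyl), C6 (OAc). The plan rests on the C2=C3 double bond of the single carbocycle lying between the oxygen-bearing carbons C1 and C4 (the imprint of a 1,4-dioxygenated diene), and on the C6–O bond trans to the C5 isopropyl group (the imprint of a trans enone after a carbon-to-oxygen switch).
Late stage: C1 ketone from a C1 silyl ether, C7 tiglate by acylation, C4 tiglate by Mitsunobu inversion of a C4 alcohol, C6 acetate by Baeyer–Villiger oxidation of a C6 acetyl group.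
Key disconnection: C4–C5 and C1–C6, an enantioselective Diels–Alder reaction of a (1Z,3E)-1-silyloxy-4-acetoxy diene with (E)-5-methylhex-3-en-2-one, which forms the only ring and four stereocentres.
Diene: from 2,2-dimethyl-1,3-dioxan-5-one by olefination, reduction, acetylation, acetal removal, self-limiting mono-oxidation of the symmetric diol, then one-pot silylation and silyl dienolisation; this replaces a statistical mono-deprotection of two equivalent silyl ethers.

Key step: step 7

Assumption (sense of induction): the (S)-configured oxazaborolidinium ion is taken to give the (1R,4S,5R,6R) adduct, by analogy with the α-C–H···O binding model for enones; if the sense proves opposite, the (R)-configured catalyst is used with no other change.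
Abbreviations: TBS = tert-butyldimethylsilyl; tigloyl = (E)-2-methylbut-2-enoyl. Locants and descriptors of ring compounds follow the target numbering above.

**Route**

Step 1
Reactants: 1 2,2-dimethyl-1,3-dioxan-5-one; 2 triethyl phosphonoacetate
Product: 3 ethyl 2-(2,2-dimethyl-1,3-dioxan-5-ylidene)acetate
Conditions: NaH, THF, 0 °C → rt
Reagents that add atoms: none
Why: Horner–Wadsworth–Emmons olefination of the reactive α,α'-dioxygenated ketone by the sodium phosphonate anion should give the exocyclic unsaturated ester; the ketone is symmetric, so no alkene geometry arises.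

Step 2
Reactants: 3 ethyl 2-(2,2-dimethyl-1,3-dioxan-5-ylidene)acetate
Product: 4 2-(2,2-dimethyl-1,3-dioxan-5-ylidene)ethan-1-ol
Conditions: i-Bu2AlH (2.2 equiv), CH2Cl2, –78 °C; aq. potassium sodium tartrate
Reagents that add atoms: none
Why: 1,2-Reduction of the conjugated ester by the aluminium hydride at low temperature should give the allylic alcohol, the acetonide being inert to hydride.

Step 3
Reactants: 4 2-(2,2-dimethyl-1,3-dioxan-5-ylidene)ethan-1-ol
Product: 5 2-(2,2-dimethyl-1,3-dioxan-5-ylidene)ethyl acetate
Conditions: Ac2O, pyridine, DMAP (cat.), CH2Cl2, 0 °C → rt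
Reagents that add atoms: acetic anhydride, CC(=O)OC(C)=O
Why: DMAP-catalysed acylation of the primary allylic alcohol installs the acetate that later becomes the C4 oxygen substituent and the weaker of the two diene donors.

Step 4
Reactants: 5 2-(2,2-dimethyl-1,3-dioxan-5-ylidene)ethyl acetate
Product: 6 4-hydroxy-3-(hydroxymethyl)but-2-en-1-yl acetate
Conditions: AcOH–H2O (4:1), rt; toluene azeotrope
Reagents that add atoms: none
Why: Acid-catalysed acetal hydrolysis frees the two equivalent hydroxymethyl arms, and the primary acetate should survive aqueous acetic acid at room temperature.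

Step 5
Reactants: 6 4-hydroxy-3-(hydroxymethyl)but-2-en-1-yl acetate
Product: 7 4-acetoxy-2-(hydroxymethyl)but-2-enal (E/Z mixture, used as such)
Conditions: MnO2 (activated, excess), CH2Cl2, rt
Reagents that add atoms: none
Why: Allylic oxidation with MnO2 should stop after one arm, because the first aldehyde makes the alkene electron-poor and the remaining hydroxymethyl group a poor substrate; the two arms of 6 are equivalent and the alkene geometry is erased in step 6.

Step 6
Reactants: 7 4-acetoxy-2-(hydroxymethyl)but-2-enal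
Product: 9 (1Z,3E)-4-acetoxy-1-(tert-butyldimethylsilyloxy)-2-[(tert-butyldimethylsilyloxy)methyl]buta-1,3-diene, via O-silylated enal 8 (not isolated)
Conditions: TBSOTf (2.4 equiv), Et3N (5 equiv), CH2Cl2, –78 → 0 °C; filtration through basic alumina
Reagents that add atoms: tert-butyldimethylsilyl trifluoromethanesulfonate (TBSOTf), CC(C)(C)[Si](C)(C)OS(=O)(=O)C(F)(F)F
Why: O-silylation of the alcohol is followed by silyl triflate/amine soft dienolisation (aldehyde O-silylation, then γ-deprotonation at the CH2OAc carbon), in which the s-trans enal places OTBS trans to C3 (1Z) and allylic 1,3-strain turns OAc away from the fully substituted C2 (3E), so both oxygens should sit on the outside of the s-cis diene.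

Step 7
Reactants: 9 (1Z,3E)-4-acetoxy-1-(tert-butyldimethylsilyloxy)-2-[(tert-butyldimethylsilyloxy)methyl]buta-1,3-diene; 10 (E)-5-methylhex-3-en-2-one
Product: 11 (1R,4S,5R,6R)-6-acetyl-1-(tert-butyldimethylsilyloxy)-2-[(tert-butyldimethylsilyloxy)methyl]-5-isopropylcyclohex-2-en-4-yl acetate (C1–OTBS, C4–OAc and C6–acetyl mutually cis, C5–isopropyl trans to them)
Conditions: (S)-1-(2-methylphenyl)-3,3-diphenyltetrahydro-1H,3H-pyrrolo[1,2-c][1,3,2]oxazaborole (C24H24BNO, 20 mol %), HN(SO2CF3)2 (18 mol %), CH2Cl2, –78 → –40 °C; Et3N quench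
Reagents that add atoms: none
Why: The N-protonated oxazaborolidine binds the enone carbonyl and lowers its LUMO, so that diene C4, the terminus vinylogous to the C1 silyloxy donor, bonds to the β-carbon C5 slightly ahead of the C1–C6 bond in a concerted, asynchronous cycloaddition; the closest known reaction type is the chiral oxazaborolidinium-catalysed Diels–Alder reaction of enones and acrylates with silyloxy dienes. The cyclohexene ring is closed in a suprafacial (4+2) mode on both partners, the two σ-bonds forming on one face of the diene and one face of the enone. C1 and C4 come out cis because both oxygens are outside substituents of the (1Z,3E)-diene, the C6 acetyl group is cis to them through the endo transition state with the catalyst-bound carbonyl under the diene, the C5 isopropyl group is trans to acetyl because the (E)-geometry of the enone is carried over, and the absolute sense is set by the catalyst, which screens one enone face. The step needs regioselectivity (acetyl next to C1), which the silyloxy group secures by being a far stronger donor than the acetoxy group or the C2 alkyl branch, together with endo and enantiofacial selectivity from the bound Lewis acid. Cycloaddition rather than silyl transfer is favoured by the robust TBS group and the low temperature.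

Step 8
Reactants: 11 (1R,4S,5R,6R)-6-acetyl-1-(tert-butyldimethylsilyloxy)-2-[(tert-butyldimethylsilyloxy)methyl]-5-isopropylcyclohex-2-en-4-yl acetate
Product: 12 1-[(1R,4S,5R,6R)-1-(tert-butyldimethylsilyloxy)-2-[(tert-butyldimethylsilyloxy)methyl]-4-hydroxy-5-isopropylcyclohex-2-en-6-yl]ethan-1-one
Conditions: K2CO3 (0.3 equiv), MeOH, 0 °C
Reagents that add atoms: none
Why: Carbonate-catalysed transesterification removes the only ester, the C4 acetate, without touching the silyl ethers; C6 already holds its more stable equatorial configuration, so brief enolisation should not erode it.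

Step 9
Reactants: 12 1-[(1R,4S,5R,6R)-1-(tert-butyldimethylsilyloxy)-2-[(tert-butyldimethylsilyloxy)methyl]-4-hydroxy-5-isopropylcyclohex-2-en-6-yl]ethan-1-one; 13 tiglic acid
Product: 14 (1R,4R,5R,6R)-6-acetyl-1-(tert-butyldimethylsilyloxy)-2-[(tert-butyldimethylsilyloxy)methyl]-5-isopropylcyclohex-2-en-4-yl (E)-2-methylbut-2-enoate (C4–O now cis to isopropyl)
Conditions: PPh3, DIAD, toluene, 0 °C → rt
Reagents that add atoms: none
Why: Mitsunobu esterification, in which tiglate displaces the C4 alkoxyphosphonium group by SN2 with inversion and so places the C4 ester cis to the C5 isopropyl group as in the target; SN2' attack is disfavoured because C2 is fully substituted.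

Step 10
Reactants: 14 (1R,4R,5R,6R)-6-acetyl-1-(tert-butyldimethylsilyloxy)-2-[(tert-butyldimethylsilyloxy)methyl]-5-isopropylcyclohex-2-en-4-yl (E)-2-methylbut-2-enoate
Product: 15 (1S,4S,5S,6R)-6-acetoxy-1-(tert-butyldimethylsilyloxy)-2-[(tert-butyldimethylsilyloxy)methyl]-5-isopropylcyclohex-2-en-4-yl (E)-2-methylbut-2-enoate
Conditions: mCPBA, NaHCO3, CH2Cl2, rt, dark
Reagents that add atoms: meta-chloroperoxybenzoic acid (mCPBA), O=C(OO)c1cccc(Cl)c1
Why: Baeyer–Villiger oxidation, in which the secondary ring carbon C6 migrates in preference to methyl and with retention, so the acetyl group becomes the C6 acetate trans to isopropyl; the ring alkene is deactivated toward the electrophilic peracid by three allylic C–O bonds and the tiglate alkene by conjugation.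

Step 11
Reactants: 15 (1S,4S,5S,6R)-6-acetoxy-1-(tert-butyldimethylsilyloxy)-2-[(tert-butyldimethylsilyloxy)methyl]-5-isopropylcyclohex-2-en-4-yl (E)-2-methylbut-2-enoate
Product: 16 (1S,4S,5S,6R)-6-acetoxy-1-hydroxy-2-(hydroxymethyl)-5-isopropylcyclohex-2-en-4-yl (E)-2-methylbut-2-enoate
Conditions: HF·pyridine, pyridine–THF, 0 °C → rt
Reagents that add atoms: none
Why: Fluoride-mediated desilylation under mildly acidic conditions should cleave both TBS ethers while suppressing the base-induced acetyl shift from O6 to the cis O1 and leaving the esters intact.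

Step 12
Reactants: 16 (1S,4S,5S,6R)-6-acetoxy-1-hydroxy-2-(hydroxymethyl)-5-isopropylcyclohex-2-en-4-yl (E)-2-methylbut-2-enoate; 17 tigloyl chloride
Product: 18 [(1S,4S,5S,6R)-6-acetoxy-1-hydroxy-5-isopropyl-4-{[(E)-2-methylbut-2-enoyl]oxy}cyclohex-2-en-2-yl]methyl (E)-2-methylbut-2-enoate
Conditions: 2,4,6-collidine, CH2Cl2, –40 → 0 °C
Reagents that add atoms: none
Why: Chemoselective acylation, since the unhindered primary allylic C7 hydroxyl should react with the sluggish α-branched conjugated acid chloride much faster than the secondary C1 hydroxyl flanked by C2 and the C6 acetate.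

Step 13
Reactants: 18 [(1S,4S,5S,6R)-6-acetoxy-1-hydroxy-5-isopropyl-4-{[(E)-2-methylbut-2-enoyl]oxy}cyclohex-2-en-2-yl]methyl (E)-2-methylbut-2-enoate
Product: 19 CNP0218511.1, [(4S,5S,6R)-6-acetoxy-5-isopropyl-4-{[(E)-2-methylbut-2-enoyl]oxy}-1-oxocyclohex-2-en-2-yl]methyl (E)-2-methylbut-2-enoate
Conditions: Dess–Martin periodinane, NaHCO3, CH2Cl2, 0 °C → rt
Reagents that add atoms: none
Why: Dess–Martin oxidation of the secondary allylic alcohol under buffered, non-basic conditions gives the C1 enone without epimerising the now α-acetoxy C6 centre or shifting acyl groups.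

**Compound list**

1 | 2,2-dimethyl-1,3-dioxan-5-one | CC1(C)OCC(=O)CO1 | starting material
2 | triethyl phosphonoacetate | CCOC(=O)CP(=O)(OCC)OCC | starting material
3 | ethyl 2-(2,2-dimethyl-1,3-dioxan-5-ylidene)acetate | CCOC(=O)C=C1COC(C)(C)OC1 | intermediate
4 | 2-(2,2-dimethyl-1,3-dioxan-5-ylidene)ethan-1-ol | OCC=C1COC(C)(C)OC1 | intermediate
5 | 2-(2,2-dimethyl-1,3-dioxan-5-ylidene)ethyl acetate | CC(=O)OCC=C1COC(C)(C)OC1 | intermediate
6 | 4-hydroxy-3-(hydroxymethyl)but-2-en-1-yl acetate | CC(=O)OCC=C(CO)CO | intermediate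
7 | 4-acetoxy-2-(hydroxymethyl)but-2-enal (E/Z mixture) | CC(=O)OCC=C(CO)C=O | intermediate
8 | 4-acetoxy-2-[(tert-butyldimethylsilyloxy)methyl]but-2-enal (E/Z mixture, not isolated) | CC(=O)OCC=C(CO[Si](C)(C)C(C)(C)C)C=O | intermediate
9 | (1Z,3E)-4-acetoxy-1-(tert-butyldimethylsilyloxy)-2-[(tert-butyldimethylsilyloxy)methyl]buta-1,3-diene | CC(=O)O/C=C/C(CO[Si](C)(C)C(C)(C)C)=C/O[Si](C)(C)C(C)(C)C | intermediate
10 | (E)-5-methylhex-3-en-2-one | CC(=O)/C=C/C(C)C | starting material
11 | (1R,4S,5R,6R)-6-acetyl-1-(TBS-oxy)-2-[(TBS-oxy)methyl]-5-isopropylcyclohex-2-en-4-yl acetate | CC(C)(C)[Si](C)(C)OCC1=C[C@@H](OC(C)=O)[C@H](C(C)C)[C@@H](C(C)=O)[C@H]1O[Si](C)(C)C(C)(C)C | intermediate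
12 | 1-[(1R,4S,5R,6R)-1-(TBS-oxy)-2-[(TBS-oxy)methyl]-4-hydroxy-5-isopropylcyclohex-2-en-6-yl]ethan-1-one | CC(C)(C)[Si](C)(C)OCC1=C[C@@H](O)[C@H](C(C)C)[C@@H](C(C)=O)[C@H]1O[Si](C)(C)C(C)(C)C | intermediate
13 | tiglic acid, (E)-2-methylbut-2-enoic acid | C/C=C(\C)C(=O)O | starting material
14 | (1R,4R,5R,6R)-6-acetyl-1-(TBS-oxy)-2-[(TBS-oxy)methyl]-5-isopropylcyclohex-2-en-4-yl tiglate | CC(C)(C)[Si](C)(C)OCC1=C[C@H](OC(=O)/C(C)=C/C)[C@H](C(C)C)[C@@H](C(C)=O)[C@H]1O[Si](C)(C)C(C)(C)C | intermediate
15 | (1S,4S,5S,6R)-6-acetoxy-1-(TBS-oxy)-2-[(TBS-oxy)methyl]-5-isopropylcyclohex-2-en-4-yl tiglate | CC(C)(C)[Si](C)(C)OCC1=C[C@H](OC(=O)/C(C)=C/C)[C@H](C(C)C)[C@@H](OC(C)=O)[C@H]1O[Si](C)(C)C(C)(C)C | intermediate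
16 | (1S,4S,5S,6R)-6-acetoxy-1-hydroxy-2-(hydroxymethyl)-5-isopropylcyclohex-2-en-4-yl tiglate | OCC1=C[C@H](OC(=O)/C(C)=C/C)[C@H](C(C)C)[C@@H](OC(C)=O)[C@H]1O | intermediate
17 | tigloyl chloride, (E)-2-methylbut-2-enoyl chloride | C/C=C(\C)C(Cl)=O | starting material
18 | [(1S,4S,5S,6R)-6-acetoxy-1-hydroxy-5-isopropyl-4-(tigloyloxy)cyclohex-2-en-2-yl]methyl tiglate | C/C=C(\C)C(=O)OCC1=C[C@H](OC(=O)/C(C)=C/C)[C@H](C(C)C)[C@@H](OC(C)=O)[C@H]1O | intermediate
19 | CNP0218511.1, [(4S,5S,6R)-6-acetoxy-5-isopropyl-1-oxo-4-(tigloyloxy)cyclohex-2-en-2-yl]methyl tiglate | C/C=C(\C)C(=O)OCC1=C[C@H](OC(=O)/C(C)=C/C)[C@H](C(C)C)[C@@H](OC(C)=O)C1=O | target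

**Step count**

Total: 13 steps. Longest linear sequence: 13 steps (1 → 19); compounds 2, 10, 13 and 17 are purchased.

**Steps most likely to fail**

Step 7 (Diels–Alder). The β-branched enone may react too slowly at temperatures the acid-sensitive diene tolerates, so that Lewis-acid-induced diene decomposition or stepwise silyl transfer competes, and facial discrimination of an acyclic enone may be incomplete. The fallback sets out from diene 9 and changes the dienophile to the more electrophilic, commercial (E)-4-methylpent-2-enal (CC(C)/C=C/C=O), with the same oxazaborolidinium system, for which enals are the most dependable substrates; the catalyst enantiomer is chosen to give the same sense. This should give the C6-formyl analogue of 11, F1, with the same regiochemistry and endo topology. Addition of MeMgBr in THF at –78 °C, where the aldehyde reacts well ahead of the acetate, would give the 1-hydroxyethyl compound F2 as a mixture at the carbinol carbon. Dess–Martin oxidation of F2 then comes back to the route at compound 11.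

Step 10 (Baeyer–Villiger). Epoxidation of the ring alkene may outpace the slow addition of peracid to the ketone, which is flanked by the C1 silyl ether and the C5 isopropyl group. The fallback sets out from alcohol 12 and masks the alkene as part of an enone before the oxidation. Dess–Martin oxidation of 12 gives the C4 enone F3, whose C2=C3 bond is electron-poor and inert to peracid and whose conjugated ketone is a poor Baeyer–Villiger substrate. mCPBA with NaHCO3 should then convert only the acetyl group, giving the acetoxy enone F4. Reduction with NaBH4 and CeCl3·7H2O in MeOH at –78 °C should deliver hydride axially and return the pseudoequatorial C4 alcohol trans to isopropyl, F5. Mitsunobu esterification of F5 with tiglic acid 13 (PPh3, DIAD) inverts C4 and comes back to the route at compound 15.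

Step 9 (Mitsunobu). Displacement at the C4 alkoxyphosphonium ion next to the isopropyl group may be slow, so that elimination to a diene, allylic transposition or acyl transfer with retention takes over. The fallback sets out from alcohol 12 and separates activation from displacement. Chloromethanesulfonyl chloride and pyridine at 0 °C would give the C4 chloromethanesulfonate F6. Cesium tiglate F7, made from tiglic acid 13 and Cs2CO3, with 18-crown-6 in toluene should displace the sulfonate by SN2 with inversion and come back to the route at compound 14.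

**Further compounds**

F1 | step 7 | (1R,4S,5R,6R)-1-(TBS-oxy)-2-[(TBS-oxy)methyl]-6-formyl-5-isopropylcyclohex-2-en-4-yl acetate | CC(C)(C)[Si](C)(C)OCC1=C[C@@H](OC(C)=O)[C@H](C(C)C)[C@@H](C=O)[C@H]1O[Si](C)(C)C(C)(C)C
F2 | step 7 | 1-(TBS-oxy)-2-[(TBS-oxy)methyl]-6-(1-hydroxyethyl)-5-isopropylcyclohex-2-en-4-yl acetate, ring configuration as in 11, mixture at the carbinol carbon | CC(C)(C)[Si](C)(C)OCC1=C[C@@H](OC(C)=O)[C@H](C(C)C)[C@@H](C(C)O)[C@H]1O[Si](C)(C)C(C)(C)C
F3 | step 10 | 6-acetyl-1-(TBS-oxy)-2-[(TBS-oxy)methyl]-5-isopropylcyclohex-2-en-4-one, C1, C5 and C6 as in 12 | CC(C)(C)[Si](C)(C)OCC1=CC(=O)[C@H](C(C)C)[C@@H](C(C)=O)[C@H]1O[Si](C)(C)C(C)(C)C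
F4 | step 10 | 1-(TBS-oxy)-2-[(TBS-oxy)methyl]-5-isopropyl-4-oxocyclohex-2-en-6-yl acetate, C1, C5 and C6 as in 15 | CC(C)(C)[Si](C)(C)OCC1=CC(=O)[C@H](C(C)C)[C@@H](OC(C)=O)[C@H]1O[Si](C)(C)C(C)(C)C
F5 | step 10 | 1-(TBS-oxy)-2-[(TBS-oxy)methyl]-4-hydroxy-5-isopropylcyclohex-2-en-6-yl acetate, C4 hydroxyl trans to isopropyl and cis to the C1 and C6 oxygens | CC(C)(C)[Si](C)(C)OCC1=C[C@@H](O)[C@H](C(C)C)[C@@H](OC(C)=O)[C@H]1O[Si](C)(C)C(C)(C)C
F6 | step 9 | 6-acetyl-1-(TBS-oxy)-2-[(TBS-oxy)methyl]-5-isopropylcyclohex-2-en-4-yl chloromethanesulfonate, configuration as in 12 | CC(C)(C)[Si](C)(C)OCC1=C[C@@H](OS(=O)(=O)CCl)[C@H](C(C)C)[C@@H](C(C)=O)[C@H]1O[Si](C)(C)C(C)(C)C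
F7 | step 9 | cesium tiglate, cesium (E)-2-methylbut-2-enoate | C/C=C(\C)C(=O)[O-].[Cs+]
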